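Retrosynthesis (ring B locants: C1 bears the pendant catechol ring C, C2 and C3 each bear a carboxyl carbon, C4 is the vinylic CH next to ring A): cut the ester C–O bond between the C3 carboxyl and L-malate, trace C3=C4 back to a C4 ketone, then cut C2–C3.
C2–C3 is a succinate bond: C2 is α to its ester, C3 is α to its ester and to the C4 ketone, so both are enolate carbons of like polarity and can be joined by oxidising the bis-enolate.
The open keto diester is cut further at C3–carboxyl (Claisen), C4–C4a (Stille), C1–ring C (1,4-addition) and C1=C2 (olefination).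
Forward: ring A bromoaldehyde → enoate → ring C added at C1 → acetyl at C4a → β-ketoester → ring B closed by C2–C3 coupling → C4 ketone turned into C3=C4 → malate ester → deprotection.
Stereochemistry: C1 from rhodium/(S)-BINAP 1,4-addition; C2 trans to C1 by substrate control in the ring closure (also the thermodynamic isomer); the malate centre is bought as L-malate and never touched.
Protection: benzyl ethers, tert-butyl esters at C2 and on malate, allyl ester at C3, so that nothing needs aqueous base or hydrogen once the C3=C4 alkene exists.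

Key step: step 6

Assumption: 3,4-bis(benzyloxy)phenylboronic acid 5 and di-tert-butyl L-malate 18 are taken as purchasable; otherwise each is one standard step away (Br/Li exchange and borylation of 4-bromo-1,2-bis(benzyloxy)benzene; isobutene/cat. H2SO4 on L-malic acid).

Step 1
Reactants: 1 3,4-bis(benzyloxy)benzaldehyde
Product: 2 4,5-bis(benzyloxy)-2-bromobenzaldehyde
Conditions: Br2, NaOAc, AcOH, rt
Reagents that add atoms: bromine, BrBr
Why: Electrophilic aromatic bromination goes to the position para to the 3-benzyloxy group and ortho to the formyl group, the usual outcome for 3,4-dialkoxybenzaldehydes, while NaOAc takes up HBr and so protects the benzyl ethers.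

Step 2
Reactants: 2 4,5-bis(benzyloxy)-2-bromobenzaldehyde; 3 tert-butyl 2-(diethoxyphosphoryl)acetate
Product: 4 tert-butyl (2E)-3-[4,5-bis(benzyloxy)-2-bromophenyl]prop-2-enoate
Conditions: NaH, THF, 0 °C → rt
Reagents that add atoms: none
Why: Horner–Wadsworth–Emmons olefination of a non-enolisable aryl aldehyde with a stabilised phosphonate anion should give the (E)-enoate.

Step 3
Reactants: 4 tert-butyl (2E)-3-[4,5-bis(benzyloxy)-2-bromophenyl]prop-2-enoate; 5 [3,4-bis(benzyloxy)phenyl]boronic acid
Product: 6 tert-butyl (3R)-3-[4,5-bis(benzyloxy)-2-bromophenyl]-3-[3,4-bis(benzyloxy)phenyl]propanoate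
Conditions: [RhCl(C2H4)2]2 (cat.), (S)-BINAP, aq. KOH (substoichiometric), dioxane/H2O (10:1), 60–80 °C
Reagents that add atoms: none
Why: Hayashi–Miyaura reaction, in which the aryl–rhodium–(S)-BINAP species formed by transmetalation inserts the (E)-enoate from the face that is si at Cα (the face this ligand selects for (E)-enoates), which corresponds to the (3R) centre that becomes C1, and hydrolysis of the rhodium enolate releases the product; the aryl bromide, benzyl ethers and tert-butyl ester are inert to monovalent rhodium, and the sense of induction is to be confirmed on 6 before scale-up.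

Step 4
Reactants: 6 tert-butyl (3R)-3-[4,5-bis(benzyloxy)-2-bromophenyl]-3-[3,4-bis(benzyloxy)phenyl]propanoate; 7 tributyl(1-ethoxyethenyl)stannane
Product: 9 tert-butyl (3R)-3-[2-acetyl-4,5-bis(benzyloxy)phenyl]-3-[3,4-bis(benzyloxy)phenyl]propanoate, via 1-ethoxyethenyl arene 8 (not isolated)
Conditions: Pd(PPh3)4 (cat.), toluene, 110 °C; then 1 M HCl, THF, rt
Reagents that add atoms: water, O
Why: Stille coupling of the aryl bromide with the 1-ethoxyvinyl stannane (an acetyl anion equivalent), followed by mild acid hydrolysis of the enol ether, places the acetyl group (the future C4 and C3) at C4a without touching the tert-butyl ester or the C1 centre.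

Step 5
Reactants: 9 tert-butyl (3R)-3-[2-acetyl-4,5-bis(benzyloxy)phenyl]-3-[3,4-bis(benzyloxy)phenyl]propanoate; 10 diallyl carbonate
Product: 11 tert-butyl (3R)-3-{4,5-bis(benzyloxy)-2-[3-oxo-3-(prop-2-en-1-yloxy)propanoyl]phenyl}-3-[3,4-bis(benzyloxy)phenyl]propanoate
Conditions: NaH (2.5 equiv), (CH2=CHCH2O)2CO (excess), THF, reflux; AcOH quench
Reagents that add atoms: none
Why: Crossed Claisen condensation in which the methyl ketone, far more acidic than the tert-butyl ester CH2, is C-acylated by the carbonate and the equilibrium is pulled by deprotonation of the β-ketoester, while the hindered tert-butyl ester resists allyloxide.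

Step 6
Reactants: 11 tert-butyl (3R)-3-{4,5-bis(benzyloxy)-2-[3-oxo-3-(prop-2-en-1-yloxy)propanoyl]phenyl}-3-[3,4-bis(benzyloxy)phenyl]propanoate
Product: 13 2-tert-butyl 3-prop-2-en-1-yl (1R,2S)-6,7-bis(benzyloxy)-1-[3,4-bis(benzyloxy)phenyl]-4-hydroxy-1,2-dihydronaphthalene-2,3-dicarboxylate (enol of the C4 ketone), via dilithium bis-enolate 12 (not isolated)
Conditions: LiN(i-Pr)2 (2.3 equiv), THF, −78 °C; dianion cannulated into Fe(acac)3 (2.4 equiv), THF (0.01 M), −78 °C → rt; aq. NH4Cl
Reagents that add atoms: none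
Why: LiN(i-Pr)2 removes first the C3 proton between ketone and allyl ester and then one C2 proton α to the tert-butyl ester, and Fe(acac)3 oxidises the more electron-rich ester enolate by one electron to the C2 α-ester radical, which adds to C3 of the neighbouring β-ketoester enolate before a second Fe(acac)3 oxidises the resulting radical anion to the β-ketoester, isolated as its enol. The closest known reaction type is the intramolecular oxidative heterocoupling of two lithium enolates with iron or copper oxidants, including pairings of a 1,3-dicarbonyl enolate with a simple carbonyl enolate. Ring B closes in a six-membered mode, 6-endo-trig with respect to the C3=C4 enolate bond (6-exo-trig if the allyl ester enolate form is counted). The new C2 centre is controlled by the existing C1 centre, because in the half-chair transition state the C2 ester turns away from the C1 aryl group to give the trans (1R,2S) isomer, which is also the thermodynamic one and can be reached by base equilibration α to the ester, while C3 is not stereogenic in the enol. The step needs hetero- over homocoupling, C–C over C–O bond formation and freedom from aldol or Claisen side reactions: the tether and dilution make six-ring closure faster than dimerisation, a carbon radical adds to the carbon terminus of an enolate, the ketone and allyl ester are masked inside the first enolate, and adding the dianion to excess oxidant keeps the acidic product from quenching unreacted dianion.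

Step 7
Reactants: 13 2-tert-butyl 3-prop-2-en-1-yl (1R,2S)-6,7-bis(benzyloxy)-1-[3,4-bis(benzyloxy)phenyl]-4-hydroxy-1,2-dihydronaphthalene-2,3-dicarboxylate
Product: 14 2-tert-butyl 3-prop-2-en-1-yl (1R,2S)-6,7-bis(benzyloxy)-1-[3,4-bis(benzyloxy)phenyl]-4-hydroxy-1,2,3,4-tetrahydronaphthalene-2,3-dicarboxylate (mixture of C3/C4 epimers)
Conditions: NaBH4, THF/MeOH (4:1), 0 °C
Reagents that add atoms: none
Why: NaBH4 reduces the keto tautomer of the cyclic β-ketoester to the β-hydroxy ester (standard for 2-alkoxycarbonyl-1-tetralones) and leaves both esters alone; the new C3 and C4 centres form unselectively and do not matter because both are erased in step 8.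

Step 8
Reactants: 14 2-tert-butyl 3-prop-2-en-1-yl (1R,2S)-6,7-bis(benzyloxy)-1-[3,4-bis(benzyloxy)phenyl]-4-hydroxy-1,2,3,4-tetrahydronaphthalene-2,3-dicarboxylate
Product: 16 2-tert-butyl 3-prop-2-en-1-yl (1R,2S)-6,7-bis(benzyloxy)-1-[3,4-bis(benzyloxy)phenyl]-1,2-dihydronaphthalene-2,3-dicarboxylate, via C4 methanesulfonate 15 (not isolated)
Conditions: MsCl, Et3N, CH2Cl2, 0 °C; then DBU, 0 °C, short reaction time
Reagents that add atoms: none
Why: Mesylation of the benzylic C4 alcohol and E1cB elimination through the C3 ester enolate (the only β-hydrogen is on C3) should give the C3=C4 enoate conjugated with ring A, with C2 at most equilibrating toward the favoured trans arrangement.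

Step 9
Reactants: 16 2-tert-butyl 3-prop-2-en-1-yl (1R,2S)-6,7-bis(benzyloxy)-1-[3,4-bis(benzyloxy)phenyl]-1,2-dihydronaphthalene-2,3-dicarboxylate
Product: 17 (1R,2S)-6,7-bis(benzyloxy)-1-[3,4-bis(benzyloxy)phenyl]-2-(tert-butoxycarbonyl)-1,2-dihydronaphthalene-3-carboxylic acid
Conditions: Pd(PPh3)4 (cat.), morpholine, THF, rt; dilute citric acid wash
Reagents that add atoms: none
Why: Tsuji–Trost deallylation, in which zerovalent palladium ionises the allyl ester and morpholine captures the π-allyl fragment, is a neutral cleavage that spares the tert-butyl ester, the benzyl ethers, the C2 centre and the alkene position, and it is placed after removal of the C4 ketone so that no β-keto acid can decarboxylate.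

Step 10
Reactants: 17 (1R,2S)-6,7-bis(benzyloxy)-1-[3,4-bis(benzyloxy)phenyl]-2-(tert-butoxycarbonyl)-1,2-dihydronaphthalene-3-carboxylic acid; 18 di-tert-butyl L-malate
Product: 19 di-tert-butyl (2S)-2-({[(1R,2S)-6,7-bis(benzyloxy)-1-[3,4-bis(benzyloxy)phenyl]-2-(tert-butoxycarbonyl)-1,2-dihydronaphthalen-3-yl]carbonyl}oxy)butanedioate
Conditions: DCC, DMAP (cat.), CH2Cl2, 0 °C → rt
Reagents that add atoms: none
Why: Steglich esterification, in which the DMAP-derived acylpyridinium of 17 acylates the secondary hydroxyl of 18 without breaking the C–O bond at the malate centre, so its (S) configuration is retained.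

Step 11
Reactants: 19 di-tert-butyl (2S)-2-({[(1R,2S)-6,7-bis(benzyloxy)-1-[3,4-bis(benzyloxy)phenyl]-2-(tert-butoxycarbonyl)-1,2-dihydronaphthalen-3-yl]carbonyl}oxy)butanedioate
Product: 21 (2S)-2-({[(1R,2S)-2-carboxy-1-(3,4-dihydroxyphenyl)-6,7-dihydroxy-1,2-dihydronaphthalen-3-yl]carbonyl}oxy)butanedioic acid (CNP0323723.1), via tetraphenol tri-tert-butyl ester 20 (not isolated)
Conditions: BCl3, C6HMe5, CH2Cl2, −78 °C; MeOH/CHCl3 quench; then TFA/CH2Cl2 (1:1), anisole, 0 °C → rt; argon throughout
Reagents that add atoms: none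
Why: BCl3 with pentamethylbenzene as a non-Lewis-basic cation scavenger cleaves aryl benzyl ethers at −78 °C without touching the alkene and without C-benzylation of the catechols, and TFA then removes the three tert-butyl esters by loss of 2-methylpropene, leaving the acyl–malate ester and all three stereocentres untouched.

Compound list
1 | 3,4-bis(benzyloxy)benzaldehyde | O=Cc1ccc(OCc2ccccc2)c(OCc2ccccc2)c1 | starting material
2 | 4,5-bis(benzyloxy)-2-bromobenzaldehyde | O=Cc1cc(OCc2ccccc2)c(OCc2ccccc2)cc1Br | intermediate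
3 | tert-butyl 2-(diethoxyphosphoryl)acetate | CCOP(=O)(CC(=O)OC(C)(C)C)OCC | starting material
4 | tert-butyl (2E)-3-[4,5-bis(benzyloxy)-2-bromophenyl]prop-2-enoate | CC(C)(C)OC(=O)/C=C/c1cc(OCc2ccccc2)c(OCc2ccccc2)cc1Br | intermediate
5 | [3,4-bis(benzyloxy)phenyl]boronic acid | OB(O)c1ccc(OCc2ccccc2)c(OCc2ccccc2)c1 | starting material
6 | tert-butyl (3R)-3-[4,5-bis(benzyloxy)-2-bromophenyl]-3-[3,4-bis(benzyloxy)phenyl]propanoate | Brc1cc(OCc2ccccc2)c(OCc2ccccc2)cc1[C@@H](c1ccc(OCc2ccccc2)c(OCc2ccccc2)c1)CC(=O)OC(C)(C)C | intermediate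
7 | tributyl(1-ethoxyethenyl)stannane | CCCC[Sn](CCCC)(CCCC)C(=C)OCC | starting material
8 | tert-butyl (3R)-3-[4,5-bis(benzyloxy)-2-(1-ethoxyethenyl)phenyl]-3-[3,4-bis(benzyloxy)phenyl]propanoate | C=C(OCC)c1cc(OCc2ccccc2)c(OCc2ccccc2)cc1[C@@H](c1ccc(OCc2ccccc2)c(OCc2ccccc2)c1)CC(=O)OC(C)(C)C | intermediate
9 | tert-butyl (3R)-3-[2-acetyl-4,5-bis(benzyloxy)phenyl]-3-[3,4-bis(benzyloxy)phenyl]propanoate | CC(=O)c1cc(OCc2ccccc2)c(OCc2ccccc2)cc1[C@@H](c1ccc(OCc2ccccc2)c(OCc2ccccc2)c1)CC(=O)OC(C)(C)C | intermediate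
10 | diallyl carbonate (bis(prop-2-en-1-yl) carbonate) | C=CCOC(=O)OCC=C | starting material
11 | tert-butyl (3R)-3-{4,5-bis(benzyloxy)-2-[3-oxo-3-(prop-2-en-1-yloxy)propanoyl]phenyl}-3-[3,4-bis(benzyloxy)phenyl]propanoate | C=CCOC(=O)CC(=O)c1cc(OCc2ccccc2)c(OCc2ccccc2)cc1[C@@H](c1ccc(OCc2ccccc2)c(OCc2ccccc2)c1)CC(=O)OC(C)(C)C | intermediate
12 | dilithium bis-enolate of 11 (β-ketoester enolate at C3, tert-butyl ester enolate at C2) | [Li+].[Li+].C=CCOC(=O)C=C([O-])c1cc(OCc2ccccc2)c(OCc2ccccc2)cc1[C@@H](c1ccc(OCc2ccccc2)c(OCc2ccccc2)c1)C=C([O-])OC(C)(C)C | intermediate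
13 | 2-tert-butyl 3-prop-2-en-1-yl (1R,2S)-6,7-bis(benzyloxy)-1-[3,4-bis(benzyloxy)phenyl]-4-hydroxy-1,2-dihydronaphthalene-2,3-dicarboxylate | C=CCOC(=O)C1=C(O)c2cc(OCc3ccccc3)c(OCc3ccccc3)cc2[C@@H](c2ccc(OCc3ccccc3)c(OCc3ccccc3)c2)[C@@H]1C(=O)OC(C)(C)C | intermediate
14 | 2-tert-butyl 3-prop-2-en-1-yl (1R,2S)-6,7-bis(benzyloxy)-1-[3,4-bis(benzyloxy)phenyl]-4-hydroxy-1,2,3,4-tetrahydronaphthalene-2,3-dicarboxylate (C3/C4 epimers) | C=CCOC(=O)C1C(O)c2cc(OCc3ccccc3)c(OCc3ccccc3)cc2[C@@H](c2ccc(OCc3ccccc3)c(OCc3ccccc3)c2)[C@@H]1C(=O)OC(C)(C)C | intermediate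
15 | C4 methanesulfonate of 14 | C=CCOC(=O)C1C(OS(C)(=O)=O)c2cc(OCc3ccccc3)c(OCc3ccccc3)cc2[C@@H](c2ccc(OCc3ccccc3)c(OCc3ccccc3)c2)[C@@H]1C(=O)OC(C)(C)C | intermediate
16 | 2-tert-butyl 3-prop-2-en-1-yl (1R,2S)-6,7-bis(benzyloxy)-1-[3,4-bis(benzyloxy)phenyl]-1,2-dihydronaphthalene-2,3-dicarboxylate | C=CCOC(=O)C1=Cc2cc(OCc3ccccc3)c(OCc3ccccc3)cc2[C@@H](c2ccc(OCc3ccccc3)c(OCc3ccccc3)c2)[C@@H]1C(=O)OC(C)(C)C | intermediate
17 | (1R,2S)-6,7-bis(benzyloxy)-1-[3,4-bis(benzyloxy)phenyl]-2-(tert-butoxycarbonyl)-1,2-dihydronaphthalene-3-carboxylic acid (ring B locants as in the plan) | OC(=O)C1=Cc2cc(OCc3ccccc3)c(OCc3ccccc3)cc2[C@@H](c2ccc(OCc3ccccc3)c(OCc3ccccc3)c2)[C@@H]1C(=O)OC(C)(C)C | intermediate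
18 | di-tert-butyl (2S)-2-hydroxybutanedioate (di-tert-butyl L-malate) | CC(C)(C)OC(=O)C[C@H](O)C(=O)OC(C)(C)C | starting material
19 | di-tert-butyl (2S)-2-({[(1R,2S)-6,7-bis(benzyloxy)-1-[3,4-bis(benzyloxy)phenyl]-2-(tert-butoxycarbonyl)-1,2-dihydronaphthalen-3-yl]carbonyl}oxy)butanedioate | CC(C)(C)OC(=O)C[C@H](OC(=O)C1=Cc2cc(OCc3ccccc3)c(OCc3ccccc3)cc2[C@@H](c2ccc(OCc3ccccc3)c(OCc3ccccc3)c2)[C@@H]1C(=O)OC(C)(C)C)C(=O)OC(C)(C)C | intermediate
20 | di-tert-butyl (2S)-2-({[(1R,2S)-2-(tert-butoxycarbonyl)-1-(3,4-dihydroxyphenyl)-6,7-dihydroxy-1,2-dihydronaphthalen-3-yl]carbonyl}oxy)butanedioate | CC(C)(C)OC(=O)C[C@H](OC(=O)C1=Cc2cc(O)c(O)cc2[C@@H](c2ccc(O)c(O)c2)[C@@H]1C(=O)OC(C)(C)C)C(=O)OC(C)(C)C | intermediate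
21 | (2S)-2-({[(1R,2S)-2-carboxy-1-(3,4-dihydroxyphenyl)-6,7-dihydroxy-1,2-dihydronaphthalen-3-yl]carbonyl}oxy)butanedioic acid | O=C(O)C[C@H](OC(=O)C1=Cc2cc(O)c(O)cc2[C@@H](c2ccc(O)c(O)c2)[C@@H]1C(=O)O)C(=O)O | target

Total step count: 11. Longest linear sequence: 11 steps (1 → 21); 3, 5, 7, 10 and 18 enter as purchased reagents.

Steps most likely to fail

Step 6 (oxidative ring closure). The closure may suffer from proton transfer between the acidic product and unreacted dianion, from intermolecular oxidative dimerisation, or from coupling through oxygen instead of carbon. The fallback builds ring B by polar steps; it sets out from 6 and comes back at 13. The lithium enolate of 6 (LiN(i-Pr)2, THF, −78 °C) is alkylated with methyl bromoacetate, so that C2–C3 arises by enolate alkylation, to give 1-tert-butyl 4-methyl 2-{(R)-[4,5-bis(benzyloxy)-2-bromophenyl][3,4-bis(benzyloxy)phenyl]methyl}butanedioate F1 as a pair of C2 epimers that are both carried on. Methoxycarbonylation of the aryl bromide (Pd(OAc)2, dppf, CO, MeOH, Et3N, DMF, 80 °C) gives 1-tert-butyl 4-methyl 2-{(R)-[4,5-bis(benzyloxy)-2-(methoxycarbonyl)phenyl][3,4-bis(benzyloxy)phenyl]methyl}butanedioate F2. Dieckmann condensation (KOt-Bu, THF, 0 °C; aq. NH4Cl) closes C3–C4; the six-ring β-ketoester is the only product that can rest as its enolate, and C2 settles trans on base equilibration, to give 2-tert-butyl 3-methyl (1R,2S)-6,7-bis(benzyloxy)-1-[3,4-bis(benzyloxy)phenyl]-4-hydroxy-1,2-dihydronaphthalene-2,3-dicarboxylate F3. DMAP-catalysed transesterification of this β-ketoester with allyl alcohol in refluxing toluene then gives 13.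

Step 3 (asymmetric 1,4-addition). Insertion into the enoate may be slow because of the ortho bromine, so that protodeboronation of 5 wins, or the face selectivity may be insufficient or of the opposite sense. The fallback replaces asymmetric catalysis by resolution; it sets out from 4 and 5 and comes back at 6. Addition with the more active achiral diene complex [Rh(OH)(cod)]2 in dioxane/H2O should give racemic tert-butyl 3-[4,5-bis(benzyloxy)-2-bromophenyl]-3-[3,4-bis(benzyloxy)phenyl]propanoate F4. Preparative chromatography on a chiral stationary phase separates it into 6 and tert-butyl (3S)-3-[4,5-bis(benzyloxy)-2-bromophenyl]-3-[3,4-bis(benzyloxy)phenyl]propanoate F5, which is discarded.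

Step 10 (esterification). Acyl transfer from the hindered conjugated acid to the weakly nucleophilic α-hydroxy diester may be slow, with rearrangement of the activated acid to the N-acylurea. The fallback is an alkylative esterification with inversion; it sets out from 17 and comes back at 19. Mitsunobu reaction of 17 with di-tert-butyl D-malate (the (R)-alcohol), PPh3 and DIAD in THF lets the carboxylate displace the activated hydroxyl with inversion, which gives 19 with the (S) malate centre without any acyl activation; no new compound is formed.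

Further compounds
F1 | step 6 | 1-tert-butyl 4-methyl 2-{(R)-[4,5-bis(benzyloxy)-2-bromophenyl][3,4-bis(benzyloxy)phenyl]methyl}butanedioate (C2 epimers) | Brc1cc(OCc2ccccc2)c(OCc2ccccc2)cc1[C@@H](c1ccc(OCc2ccccc2)c(OCc2ccccc2)c1)C(CC(=O)OC)C(=O)OC(C)(C)C
F2 | step 6 | 1-tert-butyl 4-methyl 2-{(R)-[4,5-bis(benzyloxy)-2-(methoxycarbonyl)phenyl][3,4-bis(benzyloxy)phenyl]methyl}butanedioate (C2 epimers) | COC(=O)c1cc(OCc2ccccc2)c(OCc2ccccc2)cc1[C@@H](c1ccc(OCc2ccccc2)c(OCc2ccccc2)c1)C(CC(=O)OC)C(=O)OC(C)(C)C
F3 | step 6 | 2-tert-butyl 3-methyl (1R,2S)-6,7-bis(benzyloxy)-1-[3,4-bis(benzyloxy)phenyl]-4-hydroxy-1,2-dihydronaphthalene-2,3-dicarboxylate | COC(=O)C1=C(O)c2cc(OCc3ccccc3)c(OCc3ccccc3)cc2[C@@H](c2ccc(OCc3ccccc3)c(OCc3ccccc3)c2)[C@@H]1C(=O)OC(C)(C)C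
F4 | step 3 | racemic tert-butyl 3-[4,5-bis(benzyloxy)-2-bromophenyl]-3-[3,4-bis(benzyloxy)phenyl]propanoate | Brc1cc(OCc2ccccc2)c(OCc2ccccc2)cc1C(c1ccc(OCc2ccccc2)c(OCc2ccccc2)c1)CC(=O)OC(C)(C)C
F5 | step 3 | tert-butyl (3S)-3-[4,5-bis(benzyloxy)-2-bromophenyl]-3-[3,4-bis(benzyloxy)phenyl]propanoate | Brc1cc(OCc2ccccc2)c(OCc2ccccc2)cc1[C@H](c1ccc(OCc2ccccc2)c(OCc2ccccc2)c1)CC(=O)OC(C)(C)C
F0 | step 10 | none | none
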